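**Plan**
Retrosynthesis: ring C is opened at O1–C2 and C2–C3 (enaminone of a deoxybenzoin), the C4–C4a bond to ring A is cut next (aryl-metal plus arylacetaldehyde), and the CH2CHO arm is traced back to an ethynyl group on ring B.
The ethynyl carbon on C1′ and the prenyl CH2 on C2′ are then cut together: C1′ and C2′ are adjacent ring B carbons and C2′ is flanked by the oxygen-bearing C3′, the pattern of a 3-alkoxyaryne that takes a nucleophile at its distal carbon and an electrophile at its proximal one.
Forward: the dimethylpyran (ring D) is fused to catechol mono-MOM ether by a propargyl Claisen sequence, two directed metalations add the C7 oxygen and the C6 silyl group (chromene C6/C7/C8 = C1′/C2′/C3′), and the silyl triflate is made.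
The aryne alkynylation–prenylation follows, the alkyne becomes CH2CHO, ring A is added as an aryl-cerium reagent, and ring C is closed last while all MOM groups are removed.
Stereochemistry: the target has no stereocentre; the one carbinol centre formed on the way is racemic and is oxidised away.

Key step: step 8

Assumption: enaminones 30 and 31 (and the fallback enaminone) are drawn as E isomers; the push–pull double bond equilibrates easily and its geometry has no bearing on ring closure.

**Route**

Step 1
Reactants: 1 catechol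
Product: 2 2-(methoxymethoxy)phenol
Conditions: NaH (1.0 equiv), THF/DMF, 0 °C; MOMCl (1.0 equiv), 0 °C to rt; catechol in slight excess
Reagents that add atoms: chloromethyl methyl ether, COCCl
Why: Williamson-type O-alkylation of the catechol monoanion with the very reactive chloromethyl ether should stop largely at the monoether when one equivalent of base is used, because the second phenol is much harder to deprotonate once the first is ionised.

Step 2
Reactants: 2 2-(methoxymethoxy)phenol, 3 3-chloro-3-methylbut-1-yne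
Product: 4 1-(methoxymethoxy)-2-[(2-methylbut-3-yn-2-yl)oxy]benzene
Conditions: DBU, CuCl2·2H2O (cat.), MeCN, 0 °C
Reagents that add atoms: none
Why: Copper-catalysed O-propargylation of phenols with tertiary propargylic chlorides is the standard entry to aryl 1,1-dimethylpropargyl ethers and is compatible with the acetal.

Step 3
Reactants: 4 1-(methoxymethoxy)-2-[(2-methylbut-3-yn-2-yl)oxy]benzene
Product: 5 8-(methoxymethoxy)-2,2-dimethyl-2H-chromene
Conditions: xylenes, 140 °C
Reagents that add atoms: none
Why: Aromatic propargyl Claisen rearrangement to the only free ortho position, followed by enolisation, 1,5-hydrogen shift and 6π oxa-electrocyclisation of the ortho-quinone methide, is the classical route to 2,2-dimethyl-2H-chromenes.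

Step 4
Reactants: 5 8-(methoxymethoxy)-2,2-dimethyl-2H-chromene
Product: 8 8-(methoxymethoxy)-2,2-dimethyl-2H-chromen-7-ol, via C7-lithio chromene 6 (not isolated), via C7 dimethyl boronate 7 (not isolated)
Conditions: n-BuLi, TMEDA, THF, −78 to 0 °C; B(OMe)3, −78 °C to rt; 30% H2O2, aq. NaOH, 0 °C
Reagents that add atoms: hydrogen peroxide, OO
Why: Directed ortho-metalation by the MOM acetal, whose only free ortho position is C7, followed by borylation and alkaline peroxide oxidation of the aryl–boron bond, should place the third oxygen unambiguously, and basic peroxide does not attack the electron-rich chromene olefin.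

Step 5
Reactants: 8 8-(methoxymethoxy)-2,2-dimethyl-2H-chromen-7-ol
Product: 9 8-(methoxymethoxy)-2,2-dimethyl-2H-chromen-7-yl N-(propan-2-yl)carbamate
Conditions: i-PrNCO, Et3N (cat.), CH2Cl2, rt
Reagents that add atoms: isopropyl isocyanate, CC(C)N=C=O
Why: Base-catalysed addition of the phenol to the isocyanate (carbamoylation) installs a metalation-directing group that can later be removed under mild basic conditions.

Step 6
Reactants: 9 8-(methoxymethoxy)-2,2-dimethyl-2H-chromen-7-yl N-(propan-2-yl)carbamate
Product: 13 8-(methoxymethoxy)-2,2-dimethyl-6-(trimethylsilyl)-2H-chromen-7-yl N-(propan-2-yl)carbamate, via N-silyl carbamate 10 (not isolated), via C6-lithio N-silyl carbamate 11 (not isolated), via N-silyl C6-silyl carbamate 12 (not isolated)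
Conditions: TBSOTf, TMEDA, Et2O, 0 °C to rt; n-BuLi, TMEDA, −78 °C; TMSCl, −78 °C to rt; cold, brief aq. NaHSO4 work-up
Reagents that add atoms: chlorotrimethylsilane, C[Si](C)(C)Cl
Why: Carbamate-directed ortho-lithiation after transient N-silylation, with C6 the only ortho hydrogen, and low-temperature C-silylation is a standard preparation of ortho-silyl aryl carbamates, and the amine-complexed silyl triflate should be consumed by the carbamate nitrogen at 0 °C without cleaving the aryl MOM ether.

Step 7
Reactants: 13 8-(methoxymethoxy)-2,2-dimethyl-6-(trimethylsilyl)-2H-chromen-7-yl N-(propan-2-yl)carbamate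
Product: 15 8-(methoxymethoxy)-2,2-dimethyl-6-(trimethylsilyl)-2H-chromen-7-yl trifluoromethanesulfonate, via ortho-silyl phenol 14 (not isolated)
Conditions: Et2NH, DBU, MeCN, 40 °C; then PhNTf2, rt
Reagents that add atoms: N-phenylbis(trifluoromethanesulfonimide), O=S(=O)(N(c1ccccc1)S(=O)(=O)C(F)(F)F)C(F)(F)F
Why: Amidine-induced E1cB cleavage of the N-monoalkyl carbamate, with the isocyanate trapped by diethylamine as a urea, frees the hindered phenoxide, which is triflated in the same flask by PhNTf2 without disturbing the C–Si bond.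

Step 8
Reactants: 15 8-(methoxymethoxy)-2,2-dimethyl-6-(trimethylsilyl)-2H-chromen-7-yl trifluoromethanesulfonate, 16 ethynyltri(propan-2-yl)silane, 17 1-chloro-3-methylbut-2-ene
Product: 20 {[8-(methoxymethoxy)-2,2-dimethyl-7-(3-methylbut-2-en-1-yl)-2H-chromen-6-yl]ethynyl}tri(propan-2-yl)silane, via aryne 18 (not isolated), via arylcopper 19 (not isolated)
Conditions: CuI (10 mol %), CsF (3 equiv), MeCN/THF, 50 °C; 16 and 17 in excess, 15 added slowly
Reagents that add atoms: none
Why: Fluoride attacks the C6 silyl group and expels the C7 triflate to give aryne 18, while CuI, fluoride and alkyne 16 form the copper acetylide. Carbocupration of the strained triple bond places the alkynyl carbon on C6 and copper on C7 (arylcopper 19), and allylic substitution at the primary carbon of 17 then forms the benzylic C7–CH2 bond and returns the copper halide. The closest known reaction type is the copper-catalysed three-component coupling of arynes, terminal alkynes and allylic chlorides to 1-allyl-2-alkynylarenes. No ring is closed and no stereocentre is created. The aryne regioselectivity is secured by the C8 acetal oxygen, which distorts and polarises the aryne so that the acetylide enters at the distal, less hindered C6 and the carbon–copper bond forms at C7 next to the inductively stabilising oxygen. Linear prenylation is expected because the other allyl terminus is tertiary and the arylcopper is flanked by two ortho substituents; the chloride is chosen to slow direct allylation of the copper acetylide, and the bulky triisopropylsilyl group keeps the alkyne silylated in the presence of fluoride.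

Step 9
Reactants: 20 {[8-(methoxymethoxy)-2,2-dimethyl-7-(3-methylbut-2-en-1-yl)-2H-chromen-6-yl]ethynyl}tri(propan-2-yl)silane
Product: 21 6-ethynyl-8-(methoxymethoxy)-2,2-dimethyl-7-(3-methylbut-2-en-1-yl)-2H-chromene
Conditions: TBAF, THF, 0 °C
Reagents that add atoms: none
Why: Fluoride-mediated protodesilylation is selective for the alkynyl C–Si bond and leaves the acetal and both olefins untouched.

Step 10
Reactants: 21 6-ethynyl-8-(methoxymethoxy)-2,2-dimethyl-7-(3-methylbut-2-en-1-yl)-2H-chromene
Product: 23 2-[8-(methoxymethoxy)-2,2-dimethyl-7-(3-methylbut-2-en-1-yl)-2H-chromen-6-yl]acetaldehyde, via alkenylborane 22 (not isolated)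
Conditions: Cy2BH (1.1 equiv), THF, 0 °C; then 30% H2O2, pH 7 phosphate buffer, 0 °C
Reagents that add atoms: hydrogen peroxide, OO
Why: Anti-Markovnikov hydroboration of the terminal alkyne with a hindered dialkylborane is much faster than attack on the trisubstituted prenyl olefin or the hindered cyclic styrene, and buffered peroxide oxidation of the (E)-alkenylborane gives the enol and hence the arylacetaldehyde (hydroboration–oxidation).

Step 11
Reactants: 24 phloroglucinol
Product: 25 1,3,5-tris(methoxymethoxy)benzene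
Conditions: NaH, DMF, 0 °C; MOMCl (3.3 equiv), 0 °C to rt
Reagents that add atoms: chloromethyl methyl ether, COCCl
Why: Exhaustive Williamson O-alkylation of phloroglucinol with MOMCl gives the symmetrical tris-acetal, a standard ring A building block.

Step 12
Reactants: 23 2-[8-(methoxymethoxy)-2,2-dimethyl-7-(3-methylbut-2-en-1-yl)-2H-chromen-6-yl]acetaldehyde, 25 1,3,5-tris(methoxymethoxy)benzene
Product: 28 rac-2-[8-(methoxymethoxy)-2,2-dimethyl-7-(3-methylbut-2-en-1-yl)-2H-chromen-6-yl]-1-[2,4,6-tris(methoxymethoxy)phenyl]ethan-1-ol, via aryllithium 26 (not isolated), via arylcerium dichloride 27 (not isolated)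
Conditions: 25, n-BuLi, THF, 0 °C; anhydrous CeCl3, −78 °C; then 23, −78 °C; aq. NH4Cl
Reagents that add atoms: none
Why: Directed ortho-lithiation between two MOM groups and transmetalation to the weakly basic organocerium reagent should allow 1,2-addition to the easily enolised arylacetaldehyde (organocerium carbonyl addition), the carbinol centre forming as a racemate that the next step removes.

Step 13
Reactants: 28 rac-2-[8-(methoxymethoxy)-2,2-dimethyl-7-(3-methylbut-2-en-1-yl)-2H-chromen-6-yl]-1-[2,4,6-tris(methoxymethoxy)phenyl]ethan-1-ol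
Product: 29 2-[8-(methoxymethoxy)-2,2-dimethyl-7-(3-methylbut-2-en-1-yl)-2H-chromen-6-yl]-1-[2,4,6-tris(methoxymethoxy)phenyl]ethan-1-one
Conditions: Dess–Martin periodinane, NaHCO3, CH2Cl2, 0 °C to rt
Reagents that add atoms: none
Why: Dess–Martin oxidation of the secondary benzylic alcohol runs under buffered, near-neutral conditions that spare the acetals, the chromene and the prenyl group, and it erases the racemic centre.

Step 14
Reactants: 29 2-[8-(methoxymethoxy)-2,2-dimethyl-7-(3-methylbut-2-en-1-yl)-2H-chromen-6-yl]-1-[2,4,6-tris(methoxymethoxy)phenyl]ethan-1-one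
Product: 30 (2E)-3-(dimethylamino)-2-[8-(methoxymethoxy)-2,2-dimethyl-7-(3-methylbut-2-en-1-yl)-2H-chromen-6-yl]-1-[2,4,6-tris(methoxymethoxy)phenyl]prop-2-en-1-one
Conditions: DMF dimethyl acetal, toluene, 95 °C
Reagents that add atoms: N,N-dimethylformamide dimethyl acetal, COC(OC)N(C)C
Why: Condensation of the doubly activated methylene of a deoxybenzoin with DMF dimethyl acetal (enaminone formation) introduces the one-carbon unit that becomes C2 of ring C.

Step 15
Reactants: 30 (2E)-3-(dimethylamino)-2-[8-(methoxymethoxy)-2,2-dimethyl-7-(3-methylbut-2-en-1-yl)-2H-chromen-6-yl]-1-[2,4,6-tris(methoxymethoxy)phenyl]prop-2-en-1-one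
Product: 33 5,7-dihydroxy-3-[8-hydroxy-2,2-dimethyl-7-(3-methylbut-2-en-1-yl)-2H-chromen-6-yl]-4H-chromen-4-one, via ortho-hydroxy enaminone 31 (not isolated), via tris-MOM isoflavone 32 (not isolated)
Conditions: HCl (1.25 M in MeOH), 0 to 40 °C
Reagents that add atoms: none
Why: Methanolic hydrogen chloride transfers the MOM groups to methanol, the first freed ortho phenol adds to the protonated enaminone and expels dimethylamine (6-endo addition–elimination, the standard enaminone route to chromones), and the remaining acetals are cleaved at a temperature low enough that the ortho-prenyl phenol should not cyclise.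

**Compound list**
1 | catechol (benzene-1,2-diol) | Oc1ccccc1O | starting material
2 | 2-(methoxymethoxy)phenol | COCOc1ccccc1O | intermediate
3 | 3-chloro-3-methylbut-1-yne | C#CC(C)(C)Cl | starting material
4 | 1-(methoxymethoxy)-2-[(2-methylbut-3-yn-2-yl)oxy]benzene | COCOc1ccccc1OC(C)(C)C#C | intermediate
5 | 8-(methoxymethoxy)-2,2-dimethyl-2H-chromene | COCOc1cccc2C=CC(C)(C)Oc12 | intermediate
6 | [8-(methoxymethoxy)-2,2-dimethyl-2H-chromen-7-yl]lithium (formed in the flask) | [Li]c1ccc2C=CC(C)(C)Oc2c1OCOC | intermediate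
7 | dimethyl [8-(methoxymethoxy)-2,2-dimethyl-2H-chromen-7-yl]boronate (formed in the flask) | COB(OC)c1ccc2C=CC(C)(C)Oc2c1OCOC | intermediate
8 | 8-(methoxymethoxy)-2,2-dimethyl-2H-chromen-7-ol | COCOc1c(O)ccc2C=CC(C)(C)Oc12 | intermediate
9 | 8-(methoxymethoxy)-2,2-dimethyl-2H-chromen-7-yl N-(propan-2-yl)carbamate | CC(C)NC(=O)Oc1ccc2C=CC(C)(C)Oc2c1OCOC | intermediate
10 | 8-(methoxymethoxy)-2,2-dimethyl-2H-chromen-7-yl N-[tert-butyl(dimethyl)silyl]-N-(propan-2-yl)carbamate (formed in the flask) | CC(C)N([Si](C)(C)C(C)(C)C)C(=O)Oc1ccc2C=CC(C)(C)Oc2c1OCOC | intermediate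
11 | C6-lithio derivative of 10 (formed in the flask) | CC(C)N([Si](C)(C)C(C)(C)C)C(=O)Oc1c([Li])cc2C=CC(C)(C)Oc2c1OCOC | intermediate
12 | 8-(methoxymethoxy)-2,2-dimethyl-6-(trimethylsilyl)-2H-chromen-7-yl N-[tert-butyl(dimethyl)silyl]-N-(propan-2-yl)carbamate (formed in the flask) | CC(C)N([Si](C)(C)C(C)(C)C)C(=O)Oc1c([Si](C)(C)C)cc2C=CC(C)(C)Oc2c1OCOC | intermediate
13 | 8-(methoxymethoxy)-2,2-dimethyl-6-(trimethylsilyl)-2H-chromen-7-yl N-(propan-2-yl)carbamate | CC(C)NC(=O)Oc1c([Si](C)(C)C)cc2C=CC(C)(C)Oc2c1OCOC | intermediate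
14 | 8-(methoxymethoxy)-2,2-dimethyl-6-(trimethylsilyl)-2H-chromen-7-ol (formed in the flask) | COCOc1c(O)c([Si](C)(C)C)cc2C=CC(C)(C)Oc12 | intermediate
15 | 8-(methoxymethoxy)-2,2-dimethyl-6-(trimethylsilyl)-2H-chromen-7-yl trifluoromethanesulfonate | COCOc1c(OS(=O)(=O)C(F)(F)F)c([Si](C)(C)C)cc2C=CC(C)(C)Oc12 | intermediate
16 | ethynyltri(propan-2-yl)silane | C#C[Si](C(C)C)(C(C)C)C(C)C | starting material
17 | 1-chloro-3-methylbut-2-ene (prenyl chloride) | CC(C)=CCCl | starting material
18 | 6,7-didehydro-8-(methoxymethoxy)-2,2-dimethyl-2H-chromene, the aryne (formed in the flask) | COCOC1=C2OC(C)(C)C=CC2=CC#C1 | intermediate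
19 | [8-(methoxymethoxy)-2,2-dimethyl-6-{[tri(propan-2-yl)silyl]ethynyl}-2H-chromen-7-yl]copper (formed in the flask) | [Cu]c1c(C#C[Si](C(C)C)(C(C)C)C(C)C)cc2C=CC(C)(C)Oc2c1OCOC | intermediate
20 | {[8-(methoxymethoxy)-2,2-dimethyl-7-(3-methylbut-2-en-1-yl)-2H-chromen-6-yl]ethynyl}tri(propan-2-yl)silane | CC(C)[Si](C(C)C)(C(C)C)C#Cc1cc2C=CC(C)(C)Oc2c(OCOC)c1CC=C(C)C | intermediate
21 | 6-ethynyl-8-(methoxymethoxy)-2,2-dimethyl-7-(3-methylbut-2-en-1-yl)-2H-chromene | C#Cc1cc2C=CC(C)(C)Oc2c(OCOC)c1CC=C(C)C | intermediate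
22 | dicyclohexyl{(E)-2-[8-(methoxymethoxy)-2,2-dimethyl-7-(3-methylbut-2-en-1-yl)-2H-chromen-6-yl]ethenyl}borane (formed in the flask) | C1CCCCC1B(/C=C/c1cc2C=CC(C)(C)Oc2c(OCOC)c1CC=C(C)C)C1CCCCC1 | intermediate
23 | 2-[8-(methoxymethoxy)-2,2-dimethyl-7-(3-methylbut-2-en-1-yl)-2H-chromen-6-yl]acetaldehyde | O=CCc1cc2C=CC(C)(C)Oc2c(OCOC)c1CC=C(C)C | intermediate
24 | phloroglucinol (benzene-1,3,5-triol) | Oc1cc(O)cc(O)c1 | starting material
25 | 1,3,5-tris(methoxymethoxy)benzene | COCOc1cc(OCOC)cc(OCOC)c1 | intermediate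
26 | [2,4,6-tris(methoxymethoxy)phenyl]lithium (formed in the flask) | [Li]c1c(OCOC)cc(OCOC)cc1OCOC | intermediate
27 | dichloro[2,4,6-tris(methoxymethoxy)phenyl]cerium (formed in the flask) | Cl[Ce](Cl)c1c(OCOC)cc(OCOC)cc1OCOC | intermediate
28 | rac-2-[8-(methoxymethoxy)-2,2-dimethyl-7-(3-methylbut-2-en-1-yl)-2H-chromen-6-yl]-1-[2,4,6-tris(methoxymethoxy)phenyl]ethan-1-ol (racemate) | COCOc1cc(OCOC)cc(OCOC)c1C(O)Cc1cc2C=CC(C)(C)Oc2c(OCOC)c1CC=C(C)C | intermediate
29 | 2-[8-(methoxymethoxy)-2,2-dimethyl-7-(3-methylbut-2-en-1-yl)-2H-chromen-6-yl]-1-[2,4,6-tris(methoxymethoxy)phenyl]ethan-1-one | COCOc1cc(OCOC)cc(OCOC)c1C(=O)Cc1cc2C=CC(C)(C)Oc2c(OCOC)c1CC=C(C)C | intermediate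
30 | (2E)-3-(dimethylamino)-2-[8-(methoxymethoxy)-2,2-dimethyl-7-(3-methylbut-2-en-1-yl)-2H-chromen-6-yl]-1-[2,4,6-tris(methoxymethoxy)phenyl]prop-2-en-1-one | CN(C)/C=C(\c1cc2C=CC(C)(C)Oc2c(OCOC)c1CC=C(C)C)C(=O)c1c(OCOC)cc(OCOC)cc1OCOC | intermediate
31 | (2E)-3-(dimethylamino)-1-[2-hydroxy-4,6-bis(methoxymethoxy)phenyl]-2-[8-(methoxymethoxy)-2,2-dimethyl-7-(3-methylbut-2-en-1-yl)-2H-chromen-6-yl]prop-2-en-1-one (formed in the flask) | CN(C)/C=C(\c1cc2C=CC(C)(C)Oc2c(OCOC)c1CC=C(C)C)C(=O)c1c(O)cc(OCOC)cc1OCOC | intermediate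
32 | 5,7-bis(methoxymethoxy)-3-[8-(methoxymethoxy)-2,2-dimethyl-7-(3-methylbut-2-en-1-yl)-2H-chromen-6-yl]-4H-chromen-4-one (formed in the flask) | COCOc1cc(OCOC)c2c(c1)occ(-c1cc3C=CC(C)(C)Oc3c(OCOC)c1CC=C(C)C)c2=O | intermediate
33 | 5,7-dihydroxy-3-[8-hydroxy-2,2-dimethyl-7-(3-methylbut-2-en-1-yl)-2H-chromen-6-yl]-4H-chromen-4-one (CNP0136924.0) | CC(C)=CCc1c(-c2coc3cc(O)cc(O)c3c2=O)cc2c(c1O)OC(C)(C)C=C2 | target

**Step count**
Total: 15 steps. Longest linear sequence: 14 steps (steps 1–10 and 12–15); step 11 is the one-step side branch to the ring A fragment.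

**Steps most likely to fail, with fallbacks**

Step 8. Arylcopper 19 may attack the tertiary terminus of the prenyl electrophile, it may be protonated by alkyne 16 before it is allylated, or the copper acetylide may be allylated directly. Fallback: from 15, the same aryne coupling is run with 16 and allyl chloride, which has no regiochemical ambiguity and is the electrophile for which the coupling is established, to give {[7-allyl-8-(methoxymethoxy)-2,2-dimethyl-2H-chromen-6-yl]ethynyl}tri(propan-2-yl)silane F1. Olefin cross-metathesis of F1 with excess 2-methylbut-2-ene (second-generation Grubbs catalyst, RuCl2(=CHPh)(H2IMes)(PCy3), CH2Cl2, 40 °C) then converts the allyl group into the prenyl group and returns to the route at 20. The bulky silylalkyne and the hindered cyclic styrene should stay out of the metathesis.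

Step 12. The aryl-metal may deprotonate the acidic benzylic α-position of aldehyde 23, leading to self-aldol condensation instead of carbonyl addition. Fallback: from 23, Pinnick oxidation (NaClO2, NaH2PO4, 2-methylbut-2-ene, t-BuOH/H2O) gives 2-[8-(methoxymethoxy)-2,2-dimethyl-7-(3-methylbut-2-en-1-yl)-2H-chromen-6-yl]acetic acid F2. Activation with carbonyldiimidazole and treatment with MeNHOMe·HCl gives N-methoxy-N-methyl-2-[8-(methoxymethoxy)-2,2-dimethyl-7-(3-methylbut-2-en-1-yl)-2H-chromen-6-yl]acetamide F3. Addition of aryllithium 26 (from 25 and n-BuLi, THF, −78 °C; Weinreb ketone synthesis) then gives ketone 29 directly, so the fallback rejoins the route at 29 and bypasses steps 12 and 13. Amide that is only enolised is recovered on work-up rather than destroyed.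

Step 15. Under Brønsted acid the liberated C8 phenol may add to the neighbouring prenyl double bond (chroman formation), or the chromene may be hydrated, before all four acetals are gone. Fallback: from 30, the aryl MOM ethers are cleaved under non-protic, amine-buffered conditions (TMSOTf, 2,2′-bipyridyl, CH2Cl2, 0 °C, then water, which hydrolyses the aryl silyl ethers) to give (2E)-3-(dimethylamino)-2-[8-hydroxy-2,2-dimethyl-7-(3-methylbut-2-en-1-yl)-2H-chromen-6-yl]-1-(2,4,6-trihydroxyphenyl)prop-2-en-1-one F4. Gentle warming of F4 in EtOH, with a trace of AcOH if needed, closes ring C with loss of dimethylamine and arrives at 33.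

**Further compounds**
F1 | step 8 | {[7-allyl-8-(methoxymethoxy)-2,2-dimethyl-2H-chromen-6-yl]ethynyl}tri(propan-2-yl)silane | CC(C)[Si](C(C)C)(C(C)C)C#Cc1cc2C=CC(C)(C)Oc2c(OCOC)c1CC=C
F2 | step 12 | 2-[8-(methoxymethoxy)-2,2-dimethyl-7-(3-methylbut-2-en-1-yl)-2H-chromen-6-yl]acetic acid | OC(=O)Cc1cc2C=CC(C)(C)Oc2c(OCOC)c1CC=C(C)C
F3 | step 12 | N-methoxy-N-methyl-2-[8-(methoxymethoxy)-2,2-dimethyl-7-(3-methylbut-2-en-1-yl)-2H-chromen-6-yl]acetamide | CON(C)C(=O)Cc1cc2C=CC(C)(C)Oc2c(OCOC)c1CC=C(C)C
F4 | step 15 | (2E)-3-(dimethylamino)-2-[8-hydroxy-2,2-dimethyl-7-(3-methylbut-2-en-1-yl)-2H-chromen-6-yl]-1-(2,4,6-trihydroxyphenyl)prop-2-en-1-one | CN(C)/C=C(\c1cc2C=CC(C)(C)Oc2c(O)c1CC=C(C)C)C(=O)c1c(O)cc(O)cc1O
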